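Numbering: ring A is the benzo ring (C4a, C5–C8, C8a), ring B the dioxane (O1, C2, C3, O4), ring C the aryl group on C2. C3 carries the methyl, C5 the methoxy and C7 the propenyl group, and this numbering is kept for all bicyclic compounds.
Cuts: first the phenol protecting group and the side-chain C=C (back to a masked C7 aldehyde). Then both aryl–oxygen bonds of ring B, C8a–O1 and C4a–O4, are cut in one stroke, and last the C2–ring C bond (aryl Grignard plus a lactic acid derivative).
Enabling feature: O1 and O4 sit on adjacent carbons of ring A, so ring A can act as an aryne (C4a≡C8a). Only the C5 methoxy group, next to C4a, tells its two ends apart: it sends an oxygen nucleophile to C8a and leaves the carbanion on C4a for an oxygen electrophile.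
Forward: rings A and C are bought. The C2–C3 chain is attached to ring C, its C3 oxygen is made electrophilic as a tert-butyl peroxide, ring B closes in the union with the aryne, and the side chain is finished last.
Stereochemistry: C3 comes from ethyl (S)-lactate and is inverted once (S to R) when tert-butyl peroxide anion displaces a mesylate. C2 (R) is set by chelation-controlled reduction of an α-benzyloxy ketone, the ring closure touches neither centre, and the E alkene comes from a Julia–Kocienski olefination.
Key step: step 13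

Assumption: 5-(ethylsulfonyl)-1-phenyl-1H-tetrazole, benzyl 2,2,2-trichloroacetimidate and anhydrous tert-butyl hydroperoxide in decane are taken as purchasable, and Zn(BH4)2 is used as an ethereal stock solution made beforehand from ZnCl2 and NaBH4.

Step 1
Reactants: 1 5-bromovanillin (3-bromo-4-hydroxy-5-methoxybenzaldehyde)
Product: 2 2-bromo-4-(1,3-dioxolan-2-yl)-6-methoxyphenol
Conditions: HOCH2CH2OH, p-TsOH·H2O (cat.), toluene, reflux, azeotropic removal of water
Reagents that add atoms: ethylene glycol, OCCO
Why: Acid-catalysed acetalisation with azeotropic removal of water masks the aldehyde, which would not survive n-butyllithium, the alkoxide or the aryl anion of the later steps, and the free phenol is a spectator.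

Step 2
Reactants: 2 2-bromo-4-(1,3-dioxolan-2-yl)-6-methoxyphenol
Product: 6 4-(1,3-dioxolan-2-yl)-2-methoxy-6-(trimethylsilyl)phenyl trifluoromethanesulfonate, via trimethylsilyl ether 3 (not isolated), via aryllithium 4 (not isolated), via lithium phenoxide 5 (not isolated)
Conditions: (Me3Si)2NH, THF, 70 °C, then evaporation; n-BuLi, THF, −78 °C; Tf2O, −78 °C; aq. NaHCO3
Reagents that add atoms: hexamethyldisilazane, C[Si](C)(C)N[Si](C)(C)C; trifluoromethanesulfonic anhydride, O=S(=O)(OS(=O)(=O)C(F)(F)F)C(F)(F)F
Why: O-silylation, bromine–lithium exchange, retro-Brook migration of silicon from oxygen to the lithiated carbon and O-triflation of the resulting phenoxide form the standard one-flask entry to ortho-silylaryl triflates from 2-bromophenols, and the dioxolane is inert to all four events at low temperature.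

Step 3
Reactants: 7 4-bromo-2,6-dimethoxyphenol
Product: 8 5-bromo-1,3-dimethoxy-2-(methoxymethoxy)benzene
Conditions: MOMCl, i-Pr2NEt, CH2Cl2, 0 °C → rt
Reagents that add atoms: chloromethyl methyl ether, COCCl
Why: Williamson-type O-alkylation gives a methoxymethyl ether that tolerates magnesium, hydride, fluoride, alkoxide and carbanions and comes off with dilute acid at the end, whereas a silyl ether would fall to fluoride in step 13 and a benzyl ether could not be hydrogenolysed beside the propenyl group.

Step 4
Reactants: 9 ethyl (S)-lactate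
Product: 10 ethyl (S)-2-(benzyloxy)propanoate
Conditions: BnOC(=NH)CCl3, TfOH (cat.), cyclohexane/CH2Cl2, rt
Reagents that add atoms: benzyl 2,2,2-trichloroacetimidate, ClC(Cl)(Cl)C(=N)OCc1ccccc1
Why: Acid-catalysed benzylation with the trichloroacetimidate needs no base, so the lactate stereocentre (the future C3) keeps its S configuration, and a benzyl ether is a good chelating group for step 7.

Step 5
Reactants: 10 ethyl (S)-2-(benzyloxy)propanoate
Product: 11 (S)-2-(benzyloxy)-N-methoxy-N-methylpropanamide
Conditions: MeNH(OMe)·HCl, i-PrMgCl, THF, −20 → 0 °C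
Reagents that add atoms: N,O-dimethylhydroxylamine hydrochloride, CNOC.Cl
Why: Weinreb amide formation from the ester with the chloromagnesium amide of N,O-dimethylhydroxylamine runs below 0 °C and leaves the α-alkoxy stereocentre untouched.

Step 6
Reactants: 8 5-bromo-1,3-dimethoxy-2-(methoxymethoxy)benzene; 11 (S)-2-(benzyloxy)-N-methoxy-N-methylpropanamide
Product: 13 (S)-2-(benzyloxy)-1-[3,5-dimethoxy-4-(methoxymethoxy)phenyl]propan-1-one, via arylmagnesium bromide 12 (not isolated)
Conditions: 8, Mg, THF, 40 °C; then 11, 0 °C → rt; aq. NH4Cl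
Reagents that add atoms: none
Why: Grignard addition to a Weinreb amide stops at the magnesium-chelated tetrahedral adduct, so the ketone appears only on quenching and neither a second addition nor enolisation at the stereocentre should occur.

Step 7
Reactants: 13 (S)-2-(benzyloxy)-1-[3,5-dimethoxy-4-(methoxymethoxy)phenyl]propan-1-one
Product: 14 (1R,2S)-2-(benzyloxy)-1-[3,5-dimethoxy-4-(methoxymethoxy)phenyl]propan-1-ol
Conditions: Zn(BH4)2, Et2O, −30 → 0 °C; aq. NH4Cl
Reagents that add atoms: none
Why: Chelation-controlled reduction (Cram chelate model): zinc binds the carbonyl and benzyloxy oxygens in a five-membered ring and hydride comes in from the face that carries the small C2 hydrogen, which sets the new carbinol centre as 1R, anti to the 2S ether.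

Step 8
Reactants: 14 (1R,2S)-2-(benzyloxy)-1-[3,5-dimethoxy-4-(methoxymethoxy)phenyl]propan-1-ol
Product: 15 {(1R,2S)-2-(benzyloxy)-1-[3,5-dimethoxy-4-(methoxymethoxy)phenyl]propoxy}(tert-butyl)dimethylsilane
Conditions: TBSCl, imidazole, DMF, rt
Reagents that add atoms: tert-butyldimethylsilyl chloride, CC(C)(C)[Si](C)(C)Cl
Why: Silylation with TBSCl and imidazole blocks the benzylic hydroxyl, which as a free alkoxide would close an epoxide on to C2 in step 11, and these mild conditions do not disturb the methoxymethyl ether.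

Step 9
Reactants: 15 {(1R,2S)-2-(benzyloxy)-1-[3,5-dimethoxy-4-(methoxymethoxy)phenyl]propoxy}(tert-butyl)dimethylsilane
Product: 16 (1R,2S)-1-[(tert-butyldimethylsilyl)oxy]-1-[3,5-dimethoxy-4-(methoxymethoxy)phenyl]propan-2-ol
Conditions: H2 (1 atm), Pd/C, EtOAc, rt
Reagents that add atoms: none
Why: Catalytic hydrogenolysis removes the primary benzyl ether, whereas the hindered secondary benzylic silyl ether and the methoxymethyl ether are not cleaved over Pd/C in neutral ethyl acetate.

Step 10
Reactants: 16 (1R,2S)-1-[(tert-butyldimethylsilyl)oxy]-1-[3,5-dimethoxy-4-(methoxymethoxy)phenyl]propan-2-ol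
Product: 17 (1R,2S)-1-[(tert-butyldimethylsilyl)oxy]-1-[3,5-dimethoxy-4-(methoxymethoxy)phenyl]propan-2-yl methanesulfonate
Conditions: MsCl, Et3N, CH2Cl2, 0 °C
Reagents that add atoms: methanesulfonyl chloride, CS(=O)(=O)Cl
Why: Mesylation breaks only the O–H bond, so C2 stays S and now carries a leaving group that is still stable enough to be handled, unlike a triflate next to the migration-prone ring C.

Step 11
Reactants: 17 (1R,2S)-1-[(tert-butyldimethylsilyl)oxy]-1-[3,5-dimethoxy-4-(methoxymethoxy)phenyl]propan-2-yl methanesulfonate; 18 tert-butyl hydroperoxide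
Product: 20 tert-butyl{(1R,2R)-2-(tert-butylperoxy)-1-[3,5-dimethoxy-4-(methoxymethoxy)phenyl]propoxy}dimethylsilane, via potassium tert-butyl peroxide 19 (not isolated)
Conditions: t-BuOOH (decane solution, slight excess over base), KOt-Bu, DMF, 0 → 35 °C
Reagents that add atoms: none
Why: SN2 alkylation of a hydroperoxide anion by a secondary alkyl methanesulfonate is the classical route to sec-alkyl tert-butyl peroxides and goes with inversion, which turns 2S into 2R, while the weakly basic α-effect nucleophile keeps elimination in check.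

Step 12
Reactants: 20 tert-butyl{(1R,2R)-2-(tert-butylperoxy)-1-[3,5-dimethoxy-4-(methoxymethoxy)phenyl]propoxy}dimethylsilane
Product: 21 (1R,2R)-2-(tert-butylperoxy)-1-[3,5-dimethoxy-4-(methoxymethoxy)phenyl]propan-1-ol
Conditions: Bu4NF, AcOH (1:1), THF, 0 °C → rt
Reagents that add atoms: none
Why: Fluoride-mediated desilylation buffered with acetic acid frees the alcohol without leaving a basic alkoxide beside the peroxide, and dialkyl peroxides and methoxymethyl ethers are inert to fluoride.

Step 13
Reactants: 21 (1R,2R)-2-(tert-butylperoxy)-1-[3,5-dimethoxy-4-(methoxymethoxy)phenyl]propan-1-ol; 6 4-(1,3-dioxolan-2-yl)-2-methoxy-6-(trimethylsilyl)phenyl trifluoromethanesulfonate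
Product: 25 (2R,3R)-7-(1,3-dioxolan-2-yl)-5-methoxy-3-methyl-2-[3,5-dimethoxy-4-(methoxymethoxy)phenyl]-2,3-dihydro-1,4-benzodioxine, via potassium alkoxide 22 (not isolated), via aryne 23 (not isolated), via aryl anion 24 (not isolated)
Conditions: 21, KH, THF, −20 °C; then 6 (2.5 equiv), KF, 18-crown-6 (dried), THF, −20 °C → rt
Reagents that add atoms: none
Why: Proposed new method: desilylation of 6 by fluoride with loss of triflate unveils aryne 23 (triple bond C4a–C8a), alkoxide 22 adds to it to make C8a–O1, and the aryl anion 24 so formed, with its charge on C4a, substitutes at the peroxide oxygen bound to C3, expelling tert-butoxide and making C4a–O4. The closest known reaction types are the annulation of arynes from ortho-silylaryl triflates by partners that carry a nucleophile and a tethered electrophile, and the etherification of aryl or alkyl lithium and magnesium reagents with dialkyl peroxides, which is also known in an intramolecular form that gives cyclic ethers; their combination, with oxygen in both roles, has not been shown. Ring B closes by a 6-exo-tet substitution at oxygen, a geometry in which carbanion, attacked oxygen and departing oxygen can become collinear, while the tert-butyl group shields the distal oxygen. No stereocentre is created and no bond to C2 or C3 is broken, so 1R,2R in 21 is carried over as 2R,3R in 25. The step needs the alkoxide to attack C8a and not C4a, and the C5 methoxy group secures this: as in other 3-alkoxyarynes its σ-withdrawal bends the triple bond so that the carbon meta to it is the electrophilic end and the charge ends up ortho to oxygen. It also needs ring closure to be faster than protonation or base-induced loss of the peroxide, which is why KH (H2 as only by-product) and THF instead of acetonitrile are used, the alkoxide is made cold and consumed at once, and 6 is taken in excess because the released tert-butoxide also traps aryne.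

Step 14
Reactants: 25 (2R,3R)-7-(1,3-dioxolan-2-yl)-5-methoxy-3-methyl-2-[3,5-dimethoxy-4-(methoxymethoxy)phenyl]-2,3-dihydro-1,4-benzodioxine
Product: 26 (2R,3R)-2-[3,5-dimethoxy-4-(methoxymethoxy)phenyl]-5-methoxy-3-methyl-2,3-dihydro-1,4-benzodioxine-7-carbaldehyde
Conditions: 1 M aq. HCl, THF, rt
Reagents that add atoms: water, O
Why: Acid-catalysed acetal hydrolysis is very fast for the dioxolane of an electron-rich benzaldehyde, so dilute acid at room temperature should spare the phenolic methoxymethyl ether and the benzylic C2–O1 bond.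

Step 15
Reactants: 26 (2R,3R)-2-[3,5-dimethoxy-4-(methoxymethoxy)phenyl]-5-methoxy-3-methyl-2,3-dihydro-1,4-benzodioxine-7-carbaldehyde; 27 5-(ethylsulfonyl)-1-phenyl-1H-tetrazole
Product: 29 (2R,3R)-2-[3,5-dimethoxy-4-(methoxymethoxy)phenyl]-5-methoxy-3-methyl-7-[(E)-prop-1-en-1-yl]-2,3-dihydro-1,4-benzodioxine, via metallated sulfone 28 (not isolated)
Conditions: 27, KN(SiMe3)2, DME, −78 °C; then 26, −78 °C → rt
Reagents that add atoms: none
Why: Julia–Kocienski olefination: the metallated 1-phenyltetrazolyl sulfone adds to the aldehyde, Smiles rearrangement and loss of SO2 and tetrazolone follow, and with potassium in DME the anti adduct and hence the E alkene should prevail, no acidic hydrogen being present at C2 or C3.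

Step 16
Reactants: 29 (2R,3R)-2-[3,5-dimethoxy-4-(methoxymethoxy)phenyl]-5-methoxy-3-methyl-7-[(E)-prop-1-en-1-yl]-2,3-dihydro-1,4-benzodioxine
Product: 30 4-{(2R,3R)-5-methoxy-3-methyl-7-[(E)-prop-1-en-1-yl]-2,3-dihydro-1,4-benzodioxin-2-yl}-2,6-dimethoxyphenol (CNP0227775.1)
Conditions: HCl (0.5 M), MeOH, rt
Reagents that add atoms: none
Why: Acid-catalysed transacetalisation to methanol removes the methoxymethyl group, which is especially labile on a phenol flanked by two methoxy groups, under conditions dilute enough to leave the propenyl group and ring B alone.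

Compound list
1 | 5-bromovanillin | O=Cc1cc(OC)c(O)c(Br)c1 | starting material
2 | 2-bromo-4-(1,3-dioxolan-2-yl)-6-methoxyphenol | COc1cc(C2OCCO2)cc(Br)c1O | intermediate
3 | [2-bromo-4-(1,3-dioxolan-2-yl)-6-methoxyphenoxy]trimethylsilane | COc1cc(C2OCCO2)cc(Br)c1O[Si](C)(C)C | intermediate
4 | {5-(1,3-dioxolan-2-yl)-3-methoxy-2-[(trimethylsilyl)oxy]phenyl}lithium | COc1cc(C2OCCO2)cc([Li])c1O[Si](C)(C)C | intermediate
5 | lithium 4-(1,3-dioxolan-2-yl)-2-methoxy-6-(trimethylsilyl)phenoxide | [Li+].[O-]c1c(OC)cc(C2OCCO2)cc1[Si](C)(C)C | intermediate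
6 | 4-(1,3-dioxolan-2-yl)-2-methoxy-6-(trimethylsilyl)phenyl trifluoromethanesulfonate | COc1cc(C2OCCO2)cc([Si](C)(C)C)c1OS(=O)(=O)C(F)(F)F | intermediate
7 | 4-bromo-2,6-dimethoxyphenol | COc1cc(Br)cc(OC)c1O | starting material
8 | 5-bromo-1,3-dimethoxy-2-(methoxymethoxy)benzene | COCOc1c(OC)cc(Br)cc1OC | intermediate
9 | ethyl (S)-lactate | CCOC(=O)[C@H](C)O | starting material
10 | ethyl (S)-2-(benzyloxy)propanoate | CCOC(=O)[C@H](C)OCc1ccccc1 | intermediate
11 | (S)-2-(benzyloxy)-N-methoxy-N-methylpropanamide | CON(C)C(=O)[C@H](C)OCc1ccccc1 | intermediate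
12 | [3,5-dimethoxy-4-(methoxymethoxy)phenyl]magnesium bromide | COCOc1c(OC)cc([Mg]Br)cc1OC | intermediate
13 | (S)-2-(benzyloxy)-1-[3,5-dimethoxy-4-(methoxymethoxy)phenyl]propan-1-one | O=C(c1cc(OC)c(OCOC)c(OC)c1)[C@H](C)OCc1ccccc1 | intermediate
14 | (1R,2S)-2-(benzyloxy)-1-[3,5-dimethoxy-4-(methoxymethoxy)phenyl]propan-1-ol | O[C@H](c1cc(OC)c(OCOC)c(OC)c1)[C@H](C)OCc1ccccc1 | intermediate
15 | {(1R,2S)-2-(benzyloxy)-1-[3,5-dimethoxy-4-(methoxymethoxy)phenyl]propoxy}(tert-butyl)dimethylsilane | CC(C)(C)[Si](C)(C)O[C@H](c1cc(OC)c(OCOC)c(OC)c1)[C@H](C)OCc1ccccc1 | intermediate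
16 | (1R,2S)-1-[(tert-butyldimethylsilyl)oxy]-1-[3,5-dimethoxy-4-(methoxymethoxy)phenyl]propan-2-ol | CC(C)(C)[Si](C)(C)O[C@H](c1cc(OC)c(OCOC)c(OC)c1)[C@H](C)O | intermediate
17 | (1R,2S)-1-[(tert-butyldimethylsilyl)oxy]-1-[3,5-dimethoxy-4-(methoxymethoxy)phenyl]propan-2-yl methanesulfonate | CC(C)(C)[Si](C)(C)O[C@H](c1cc(OC)c(OCOC)c(OC)c1)[C@H](C)OS(C)(=O)=O | intermediate
18 | tert-butyl hydroperoxide | CC(C)(C)OO | starting material
19 | potassium tert-butyl peroxide | [K+].CC(C)(C)O[O-] | intermediate
20 | tert-butyl{(1R,2R)-2-(tert-butylperoxy)-1-[3,5-dimethoxy-4-(methoxymethoxy)phenyl]propoxy}dimethylsilane | CC(C)(C)[Si](C)(C)O[C@H](c1cc(OC)c(OCOC)c(OC)c1)[C@@H](C)OOC(C)(C)C | intermediate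
21 | (1R,2R)-2-(tert-butylperoxy)-1-[3,5-dimethoxy-4-(methoxymethoxy)phenyl]propan-1-ol | O[C@H](c1cc(OC)c(OCOC)c(OC)c1)[C@@H](C)OOC(C)(C)C | intermediate
22 | potassium (1R,2R)-2-(tert-butylperoxy)-1-[3,5-dimethoxy-4-(methoxymethoxy)phenyl]propan-1-olate | [K+].[O-][C@H](c1cc(OC)c(OCOC)c(OC)c1)[C@@H](C)OOC(C)(C)C | intermediate
23 | 5-(1,3-dioxolan-2-yl)-3-methoxybenzyne (triple bond between the future C4a and C8a) | COC1=CC(C2OCCO2)=CC#C1 | intermediate
24 | potassium 2-{(1R,2R)-2-(tert-butylperoxy)-1-[3,5-dimethoxy-4-(methoxymethoxy)phenyl]propoxy}-4-(1,3-dioxolan-2-yl)-6-methoxybenzen-1-ide | [K+].COc1cc(C2OCCO2)cc(O[C@H](c2cc(OC)c(OCOC)c(OC)c2)[C@@H](C)OOC(C)(C)C)[c-]1 | intermediate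
25 | (2R,3R)-7-(1,3-dioxolan-2-yl)-5-methoxy-3-methyl-2-[3,5-dimethoxy-4-(methoxymethoxy)phenyl]-2,3-dihydro-1,4-benzodioxine | O1CCOC1c1cc(OC)c2c(c1)O[C@H](c1cc(OC)c(OCOC)c(OC)c1)[C@@H](C)O2 | intermediate
26 | (2R,3R)-2-[3,5-dimethoxy-4-(methoxymethoxy)phenyl]-5-methoxy-3-methyl-2,3-dihydro-1,4-benzodioxine-7-carbaldehyde | O=Cc1cc(OC)c2c(c1)O[C@H](c1cc(OC)c(OCOC)c(OC)c1)[C@@H](C)O2 | intermediate
27 | 5-(ethylsulfonyl)-1-phenyl-1H-tetrazole | CCS(=O)(=O)c1nnnn1-c1ccccc1 | starting material
28 | potassium 1-[(1-phenyl-1H-tetrazol-5-yl)sulfonyl]ethan-1-ide | [K+].C[CH-]S(=O)(=O)c1nnnn1-c1ccccc1 | intermediate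
29 | (2R,3R)-2-[3,5-dimethoxy-4-(methoxymethoxy)phenyl]-5-methoxy-3-methyl-7-[(E)-prop-1-en-1-yl]-2,3-dihydro-1,4-benzodioxine | C/C=C/c1cc(OC)c2c(c1)O[C@H](c1cc(OC)c(OCOC)c(OC)c1)[C@@H](C)O2 | intermediate
30 | 4-{(2R,3R)-5-methoxy-3-methyl-7-[(E)-prop-1-en-1-yl]-2,3-dihydro-1,4-benzodioxin-2-yl}-2,6-dimethoxyphenol | C/C=C/c1cc(OC)c2c(c1)O[C@H](c1cc(OC)c(O)c(OC)c1)[C@@H](C)O2 | target

Total step count: 16. Longest linear sequence: 13 steps (9 to 30, steps 4–16). The branches are 1 to 6 (two steps) and 7 to 8 (one step).

Steps most likely to fail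

Step 13 (proposed new method).
- What may go wrong: the β-peroxy alkoxide may fragment (Grob-type C2–C3 cleavage) or collapse under base (Kornblum–DeLaMare-type) before it meets the aryne. The aryl anion may also be protonated, or may abstract the C3 hydrogen, before it reaches the peroxide oxygen.
- Fallback, known chemistry throughout: ring B is closed in two separate C–O bond formations, setting out from alcohol 16 and bromophenol 2.
- A Mitsunobu etherification (PPh3, DIAD, toluene, 0 °C → rt) joins the phenol oxygen of 2 to C2 of 16 with inversion. It should give tert-butyl{(1R,2R)-2-[2-bromo-4-(1,3-dioxolan-2-yl)-6-methoxyphenoxy]-1-[3,5-dimethoxy-4-(methoxymethoxy)phenyl]propoxy}dimethylsilane F1.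
- Bu4NF in THF then frees (1R,2R)-2-[2-bromo-4-(1,3-dioxolan-2-yl)-6-methoxyphenoxy]-1-[3,5-dimethoxy-4-(methoxymethoxy)phenyl]propan-1-ol F2.
- An intramolecular palladium-catalysed aryl ether synthesis (Pd(OAc)2, 2-(di-tert-butylphosphino)-1,1'-binaphthyl, Cs2CO3, toluene, 70 °C) closes C8a–O1 at the bromine-bearing carbon with retention at the carbinol centre. This comes back to the route at 25.
- The regiochemistry is then fixed by the positions of hydroxyl and bromine in 1.

Step 11.
- What may go wrong: substitution may be sluggish at a secondary carbon next to the branched, silyloxy-bearing C1. On warming, elimination or a 1,2-shift of the electron-rich ring C could take over.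
- Fallback: the C–OO bond is made before ring C is attached, at the far more reactive α-carbonyl position, setting out from 9.
- Weinreb amidation of the unprotected ester (MeNH(OMe)·HCl, i-PrMgCl, THF) should give (S)-2-hydroxy-N-methoxy-N-methylpropanamide F3.
- Tf2O and 2,6-lutidine at −78 °C give (S)-1-[methoxy(methyl)amino]-1-oxopropan-2-yl trifluoromethanesulfonate F4.
- Peroxide salt 19 displaces triflate with inversion at −40 °C to give (R)-2-(tert-butylperoxy)-N-methoxy-N-methylpropanamide F5.
- Grignard reagent 12 at −40 °C then leads to (R)-2-(tert-butylperoxy)-1-[3,5-dimethoxy-4-(methoxymethoxy)phenyl]propan-1-one F6, which is set free only on acidic quench.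
- F6 is reduced at once with LiBH(s-Bu)3 in THF at −78 °C. The bulky, non-chelating peroxy group should steer hydride according to the Felkin–Anh model to the syn product, which is 21, where the fallback rejoins the route.

Step 16.
- What may go wrong: acid may add methanol to the propenyl double bond or oligomerise it. It may also ionise the benzylic C2–O1 bond once the para phenol is free.
- Fallback: all acid-labile groups are removed before the alkene exists, setting out from 25.
- 2 M aq. HCl in THF at 45 °C strips the dioxolane and the methoxymethyl ether together. This gives (2R,3R)-2-(4-hydroxy-3,5-dimethoxyphenyl)-5-methoxy-3-methyl-2,3-dihydro-1,4-benzodioxine-7-carbaldehyde F7.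
- The Julia–Kocienski olefination is then run on F7 with an excess of metallated sulfone 28, the first equivalent being spent on the phenol and the remote phenoxide staying a spectator. After neutral work-up this arrives directly at 30.

Further compounds
F1 | step 13 | tert-butyl{(1R,2R)-2-[2-bromo-4-(1,3-dioxolan-2-yl)-6-methoxyphenoxy]-1-[3,5-dimethoxy-4-(methoxymethoxy)phenyl]propoxy}dimethylsilane | CC(C)(C)[Si](C)(C)O[C@H](c1cc(OC)c(OCOC)c(OC)c1)[C@@H](C)Oc1c(Br)cc(C2OCCO2)cc1OC
F2 | step 13 | (1R,2R)-2-[2-bromo-4-(1,3-dioxolan-2-yl)-6-methoxyphenoxy]-1-[3,5-dimethoxy-4-(methoxymethoxy)phenyl]propan-1-ol | O[C@H](c1cc(OC)c(OCOC)c(OC)c1)[C@@H](C)Oc1c(Br)cc(C2OCCO2)cc1OC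
F3 | step 11 | (S)-2-hydroxy-N-methoxy-N-methylpropanamide | CON(C)C(=O)[C@H](C)O
F4 | step 11 | (S)-1-[methoxy(methyl)amino]-1-oxopropan-2-yl trifluoromethanesulfonate | CON(C)C(=O)[C@H](C)OS(=O)(=O)C(F)(F)F
F5 | step 11 | (R)-2-(tert-butylperoxy)-N-methoxy-N-methylpropanamide | CON(C)C(=O)[C@@H](C)OOC(C)(C)C
F6 | step 11 | (R)-2-(tert-butylperoxy)-1-[3,5-dimethoxy-4-(methoxymethoxy)phenyl]propan-1-one | O=C(c1cc(OC)c(OCOC)c(OC)c1)[C@@H](C)OOC(C)(C)C
F7 | step 16 | (2R,3R)-2-(4-hydroxy-3,5-dimethoxyphenyl)-5-methoxy-3-methyl-2,3-dihydro-1,4-benzodioxine-7-carbaldehyde | O=Cc1cc(OC)c2c(c1)O[C@H](c1cc(OC)c(O)c(OC)c1)[C@@H](C)O2
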